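Retrosynthetic overview
Germacrane numbering is used: ring C1–C10, acrylate carbons C11–C13, C14 = CH3 on C10, C15 = CH2OH on C4. The ten-membered ring is opened at the Z C1=C10 alkene (ring-closing metathesis). The oxirane goes back to the C4=C5 allylic alcohol (Sharpless epoxidation), and the C8 ester to the alcohol plus protected 4-hydroxytiglic acid.
Enabling feature: the lactone carbinol carbon C6 lies between C7 and the C4–C5 oxirane. Without the oxirane oxygen, C4=C5–C6=C7 is a 1,3-diene. A carbon group delivered to its terminus C7 leaves an allyl unit C6–C5–C4, and its near end C6 is the only place where a carboxylate three atoms away can close a five-membered ring.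
Key disconnection: the whole α-methylene-γ-lactone ring (bonds C11–C7 and O–C6) is removed as 2-bromoacrylic acid. This leaves an acyclic bis-silylated tetraenol with one stereocentre (C8), assembled from propargyl alcohol (C15, C4, C5), leaf alcohol (C1–C3), acrolein (C6–C8) and a methallylstannane (C9, C10, C14).
Order of ring formation: γ-lactone (step 7), oxirane (step 13), ten-membered carbocycle (step 14).

Key step: step 7

Remark: the CIP descriptors at C6 and C7 change along the route (6R,7S in 17; 6R,7R in 18, 25 and 26; 6S,7R in 27 and 28) only because substituent priorities change; the spatial arrangement stays the same.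

Step 1
Reactants: 1 (Z)-hex-3-en-1-ol
Product: 2 (Z)-1-bromohex-3-ene
Conditions: CBr4, PPh3, CH2Cl2, 0 °C
Reagents that add atoms: carbon tetrabromide, BrC(Br)(Br)Br
Why: The Appel bromination replaces the primary hydroxyl by SN2 displacement of the alkoxyphosphonium ion, leaves the Z alkene untouched and forms no stereocentre.

Step 2
Reactants: 2 (Z)-1-bromohex-3-ene (2.5 equiv); 3 prop-2-yn-1-ol
Product: 6 (2Z)-2-[(3Z)-hex-3-en-1-yl]-3-iodoprop-2-en-1-ol, via hexenylmagnesium bromide 4 (not isolated), via chelated alkenylmagnesium alkoxide 5 (not isolated)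
Conditions: Mg, THF, 40 °C; then 3, CuI (10 mol %), THF, -10 °C to rt; then I2, THF, -20 to 0 °C; aqueous work-up
Reagents that add atoms: iodine, [I][I]
Why: Copper-catalysed anti-carbomagnesiation of the magnesium alkoxide of a propargylic alcohol puts the alkyl group on the inner alkyne carbon (C4) and magnesium on C5 inside a five-membered O–Mg chelate, so iodinolysis with retention fixes iodine cis to CH2OH, that is C3 trans to the future C6.

Step 3
Reactants: 6 (2Z)-2-[(3Z)-hex-3-en-1-yl]-3-iodoprop-2-en-1-ol
Product: 7 tert-butyl{[(2Z)-2-[(3Z)-hex-3-en-1-yl]-3-iodoprop-2-en-1-yl]oxy}diphenylsilane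
Conditions: TBDPSCl, imidazole, CH2Cl2, 0 °C to rt
Reagents that add atoms: tert-butylchlorodiphenylsilane, CC(C)(C)[Si](Cl)(c1ccccc1)c1ccccc1
Why: Imidazole-promoted silylation of the primary alcohol gives an allylic ether that cannot ionise under palladium catalysis and outlasts the later mild acid step.

Step 4
Reactants: 7 the TBDPS ether; 8 acrolein (3 equiv)
Product: 9 (2E,4Z,8Z)-5-{[(tert-butyldiphenylsilyl)oxy]methyl}undeca-2,4,8-trienal
Conditions: Pd(OAc)2 (5 mol %), n-Bu4NCl, NaHCO3, DMF, rt
Reagents that add atoms: none
Why: Heck vinylation under Jeffery phase-transfer conditions couples the alkenyl iodide with retention of the C4=C5 geometry at the β-carbon of acrolein, syn insertion and syn β-hydride elimination giving the E C6=C7 bond, and cyclisation onto the side-chain alkene is impossible because palladium stands trans to that chain.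

Step 5
Reactants: 9 the trienal; 10 tributyl(2-methylallyl)stannane
Product: 12 (4R,5E,7Z,11Z)-8-{[(tert-butyldiphenylsilyl)oxy]methyl}-2-methyltetradeca-1,5,7,11-tetraen-4-ol (8R in germacrane numbering), via tributylstannyl ether 11 (not isolated)
Conditions: (R)-BINOL (20 mol %), Ti(OiPr)4 (10 mol %), 4 Å MS, CH2Cl2, -20 °C; aq NaHCO3
Reagents that add atoms: none
Why: The Keck catalytic asymmetric allylation (BINOL–titanium Lewis acid, SE2' addition of the allylstannane) adds 1,2 to the unsaturated aldehyde, and the (R)-BINOL complex shields one aldehyde face so that C8 should form with R configuration.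

Step 6
Reactants: 12 the tetraenol
Product: 13 the C8 triethylsilyl ether of 12 (8R; E C6=C7; C15 cis to C6 on C4=C5)
Conditions: TESCl, imidazole, CH2Cl2, 0 °C
Reagents that add atoms: chlorotriethylsilane, CC[Si](Cl)(CC)CC
Why: Silylation turns the dienylic alcohol into a bulky, non-ionisable and acid-labile ether that serves as the steric control element of the next step, and C8 is not touched.

Step 7
Reactants: 13 the bis-silyl tetraene; 14 2-bromoacrylic acid
Product: 17 (4S,5R)-5-[(1Z,5Z)-2-{[(tert-butyldiphenylsilyl)oxy]methyl}octa-1,5-dien-1-yl]-3-methylidene-4-{(1R)-3-methyl-1-[(triethylsilyl)oxy]but-3-en-1-yl}oxolan-2-one (trans-lactone; 6R,7S,8R), via potassium 2-bromoacrylate 15 (not isolated), via oxapalladacycle 16 (not isolated)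
Conditions: 14 (1.3 equiv, syringe pump, 6 h), Pd(OAc)2 (10 mol %), P(2-furyl)3 (25 mol %), K2CO3 (3 equiv), BHT (cat.), DMF, 70 °C
Reagents that add atoms: none
Why: Proposed new method: zerovalent palladium inserts into the C–Br bond of carboxylate 15, the resulting 1-carboxylatovinylpalladium species adds syn across the E C6=C7 bond with carbon going to the less substituted diene terminus C7, and the η3-allyl unit C6–C5–C4 so formed, held by the carboxylate as the six-membered oxapalladacycle 16, forms the O–C6 bond by C–O reductive elimination and releases zerovalent palladium. The closest known reaction type is the Larock heteroannulation of 1,3-dienes by aryl and vinylic halides that carry an OH, NHR or CO2H group; what has not been shown is 2-bromoacrylic acid as the C–C–O partner on an acyclic 1,1,4-trisubstituted diene with an allylic stereocentre. The only ring closed is the γ-lactone, by 5-exo attack of oxygen on the allyl terminus C6, the 7-endo alternative at the fully substituted C4 being sterically and entropically disfavoured. C7 is set in the insertion: in the rotamer of 13 that minimises A(1,3) strain (H8 in the diene plane) the palladium reagent should approach anti to the bulky C8–OSiEt3 group, which translates 8R into the required C7 configuration. C6 is set by delivery of oxygen on the palladium-bearing face, so net syn addition to the E alkene gives the trans-lactone, and because 17 is an allylic carboxylate that zerovalent palladium can re-ionise, any cis isomer should drain to the more stable trans isomer. The step needs chemoselectivity for the diene and retention of the C4=C5 geometry: the Z-1,2-dialkyl and 1,1-dialkyl alkenes insert far more slowly and give no stabilised allyl, the silyl ethers at the allylic positions C8 and C15 cannot ionise, slow addition of 14 keeps its self-coupling and over-vinylation of 17 low, and syn-anti exchange at C4 would need an unfavourable tertiary η1-palladium species.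

Step 8
Reactants: 17 the silylated lactone
Product: 18 the C8 alcohol (6R,7R,8R): 17 with OH in place of OSiEt3
Conditions: PPTS (20 mol %), MeOH/CH2Cl2 1:4, 0 °C
Reagents that add atoms: none
Why: Acid-catalysed methanolysis separates the secondary triethylsilyl ether from the far more robust TBDPS ether, touches no stereocentre, and at 0 °C under weak acid acyl migration from O6 to O8 should stay slow.

Step 9
Reactants: 19 (tert-butyldimethylsilyloxy)acetaldehyde; 20 ethyl 2-(triphenylphosphoranylidene)propanoate
Product: 21 ethyl (2E)-4-[(tert-butyldimethylsilyl)oxy]-2-methylbut-2-enoate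
Conditions: CH2Cl2, rt
Reagents that add atoms: none
Why: The Wittig reaction of the stabilised, α-branched ylide gives the E trisubstituted enoate under the usual control for stabilised ylides.

Step 10
Reactants: 21 the ethyl ester
Product: 23 (2E)-4-[(tert-butyldimethylsilyl)oxy]-2-methylbut-2-enoic acid, via lithium carboxylate 22 (not isolated)
Conditions: LiOH·H2O, THF/MeOH/H2O, rt; then 1 M HCl to pH 4, 0 °C
Reagents that add atoms: lithium hydroxide, [Li+].[OH-]
Why: Saponification cleaves the ethyl ester by acyl substitution, and the primary TBS ether and the E alkene survive the mild base and the brief cold acidification.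

Step 11
Reactants: 18 the C8 alcohol; 23 the protected hydroxytiglic acid
Product: 25 the C8 ester (6R,7R,8R) carrying OTBDPS at C15 and OTBS on the side chain, via mixed anhydride 24 (not isolated)
Conditions: 2,4,6-Cl3C6H2COCl, Et3N, toluene, rt; then 18, DMAP, 0 °C to rt
Reagents that add atoms: none
Why: The Yamaguchi esterification acylates the hindered secondary alcohol at oxygen with retention at C8, the E acid is the thermodynamic isomer so DMAP cannot scramble it, and no alkoxide is formed that could trigger translactonisation.

Step 12
Reactants: 25 the bis-silyl ester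
Product: 26 the diol (6R,7R,8R): free C15 allylic alcohol and free 4-hydroxytiglate
Conditions: HF·pyridine, pyridine, THF, 0 °C to rt
Reagents that add atoms: none
Why: Buffered fluoride-mediated desilylation removes both primary silyl ethers and is neither basic enough for Michael addition to the α-methylene lactone nor acidic enough to ionise the allylic lactone C6–O bond.

Step 13
Reactants: 26 the diol
Product: 27 the epoxy diol (4S,5R,6S,7R,8R): 26 with a 4,5-oxirane, C3 trans to C6
Conditions: Ti(OiPr)4 (30 mol %), L-(+)-DIPT (36 mol %), t-BuOOH, 4 Å MS, CH2Cl2, -20 °C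
Reagents that add atoms: tert-butyl hydroperoxide, CC(C)(C)OO
Why: The Sharpless asymmetric epoxidation acts only on the electron-rich C4=C5 allylic alcohol (the tiglate and α-methylene alkenes are electron-poor, the other two carry no directing hydroxyl), and L-(+)-tartrate delivers oxygen to the face giving 4S,5R, which is also the face anti to C7 in the A(1,3)-locked rotamer with H6 in the alkene plane, so reagent and substrate control should be matched and syn transfer keeps C3 trans to C6.

Step 14
Reactants: 27 the epoxy diol
Product: 28 the target, (1(10)Z,4S,5R,6S,7R,8R)-4,5-epoxy-15-hydroxy-8-[(2E)-4-hydroxy-2-methylbut-2-enoyloxy]germacra-1(10),11(13)-dien-12,6-olide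
Conditions: second-generation Grubbs catalyst (15 mol %, in portions), 1,4-benzoquinone (20 mol %), toluene (0.5 mM), 80 °C, Ar sparge
Reagents that add atoms: none
Why: In the ring-closing metathesis the ruthenium carbene should load at the 1,2-disubstituted hexenyl alkene and close onto the 1,1-disubstituted methallyl alkene with loss of but-1-ene, the ten-membered ring holding the new trisubstituted alkene as the less strained Z isomer, while the tiglate and α-methylene alkenes are electron-poor and could only close a strained eight-membered ring.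

Compound list
1 | (Z)-hex-3-en-1-ol | CC/C=C\CCO | starting material
2 | (Z)-1-bromohex-3-ene | CC/C=C\CCBr | intermediate
3 | prop-2-yn-1-ol | C#CCO | starting material
4 | (Z)-hex-3-enylmagnesium bromide | CC/C=C\CC[Mg]Br | intermediate
5 | bromomagnesium (2Z)-3-(bromomagnesio)-2-[(3Z)-hex-3-enyl]prop-2-en-1-olate | Br[Mg]OC/C(CC/C=C\CC)=C\[Mg]Br | intermediate
6 | (2Z)-2-[(3Z)-hex-3-en-1-yl]-3-iodoprop-2-en-1-ol | OC/C(CC/C=C\CC)=C\I | intermediate
7 | TBDPS ether of 6 | CC(C)(C)[Si](OC/C(CC/C=C\CC)=C\I)(c1ccccc1)c1ccccc1 | intermediate
8 | acrolein | C=CC=O | starting material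
9 | (2E,4Z,8Z)-5-{[(tert-butyldiphenylsilyl)oxy]methyl}undeca-2,4,8-trienal | O=C/C=C/C=C(\CO[Si](c1ccccc1)(c1ccccc1)C(C)(C)C)CC/C=C\CC | intermediate
10 | tributyl(2-methylallyl)stannane | C=C(C)C[Sn](CCCC)(CCCC)CCCC | starting material
11 | tributylstannyl ether of 12 | C=C(C)C[C@@H](O[Sn](CCCC)(CCCC)CCCC)/C=C/C=C(\CO[Si](c1ccccc1)(c1ccccc1)C(C)(C)C)CC/C=C\CC | intermediate
12 | (4R,5E,7Z,11Z)-8-{[(tert-butyldiphenylsilyl)oxy]methyl}-2-methyltetradeca-1,5,7,11-tetraen-4-ol | C=C(C)C[C@@H](O)/C=C/C=C(\CO[Si](c1ccccc1)(c1ccccc1)C(C)(C)C)CC/C=C\CC | intermediate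
13 | triethylsilyl ether of 12 (key-step precursor) | C=C(C)C[C@@H](O[Si](CC)(CC)CC)/C=C/C=C(\CO[Si](c1ccccc1)(c1ccccc1)C(C)(C)C)CC/C=C\CC | intermediate
14 | 2-bromoacrylic acid | C=C(Br)C(=O)O | starting material
15 | potassium 2-bromoacrylate | [K+].[O-]C(=O)C(Br)=C | intermediate
16 | six-membered oxapalladacycle (drawn as the η1 form at C6, other ligands omitted) | C=C1C(=O)O[Pd][C@H](/C=C(\CO[Si](c2ccccc2)(c2ccccc2)C(C)(C)C)CC/C=C\CC)[C@H]1[C@H](O[Si](CC)(CC)CC)CC(C)=C | intermediate
17 | trans-α-methylene-γ-lactone, C8 OTES, C15 OTBDPS (6R,7S,8R) | C=C1C(=O)O[C@H](/C=C(\CO[Si](c2ccccc2)(c2ccccc2)C(C)(C)C)CC/C=C\CC)[C@H]1[C@H](O[Si](CC)(CC)CC)CC(C)=C | intermediate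
18 | C8 alcohol (6R,7R,8R) | C=C1C(=O)O[C@H](/C=C(\CO[Si](c2ccccc2)(c2ccccc2)C(C)(C)C)CC/C=C\CC)[C@H]1[C@H](O)CC(C)=C | intermediate
19 | (tert-butyldimethylsilyloxy)acetaldehyde | CC(C)(C)[Si](C)(C)OCC=O | starting material
20 | ethyl 2-(triphenylphosphoranylidene)propanoate | CCOC(=O)C(C)=P(c1ccccc1)(c1ccccc1)c1ccccc1 | starting material
21 | ethyl (2E)-4-[(tert-butyldimethylsilyl)oxy]-2-methylbut-2-enoate | CCOC(=O)/C(C)=C/CO[Si](C)(C)C(C)(C)C | intermediate
22 | lithium (2E)-4-[(tert-butyldimethylsilyl)oxy]-2-methylbut-2-enoate | [Li+].[O-]C(=O)/C(C)=C/CO[Si](C)(C)C(C)(C)C | intermediate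
23 | (2E)-4-[(tert-butyldimethylsilyl)oxy]-2-methylbut-2-enoic acid | OC(=O)/C(C)=C/CO[Si](C)(C)C(C)(C)C | intermediate
24 | mixed anhydride of 23 with 2,4,6-trichlorobenzoic acid | O=C(OC(=O)/C(C)=C/CO[Si](C)(C)C(C)(C)C)c1c(Cl)cc(Cl)cc1Cl | intermediate
25 | C8 ester, bis-silyl protected (6R,7R,8R) | C=C1C(=O)O[C@H](/C=C(\CO[Si](c2ccccc2)(c2ccccc2)C(C)(C)C)CC/C=C\CC)[C@H]1[C@H](OC(=O)/C(C)=C/CO[Si](C)(C)C(C)(C)C)CC(C)=C | intermediate
26 | diol (6R,7R,8R) | C=C1C(=O)O[C@H](/C=C(\CO)CC/C=C\CC)[C@H]1[C@H](OC(=O)/C(C)=C/CO)CC(C)=C | intermediate
27 | epoxy diol (4S,5R,6S,7R,8R) | C=C1C(=O)O[C@H]([C@H]2O[C@]2(CO)CC/C=C\CC)[C@H]1[C@H](OC(=O)/C(C)=C/CO)CC(C)=C | intermediate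
28 | CNP0187639.2 | C=C1C(=O)O[C@H]2[C@H]1[C@H](OC(=O)/C(C)=C/CO)C/C(C)=C\CC[C@@]1(CO)O[C@H]21 | target

Total step count: 14. Longest linear sequence: 12 steps (steps 1–8 and 11–14).

Steps most likely to fail

Step 7. Several processes could undermine this step:
- Migratory insertion into the hindered internal diene may be slow. Self-coupling of the bromoacrylate or a second vinylation at the exocyclic alkene of the product would then take over.
- The facial bias at C7 may be insufficient.
- Outer-sphere closure may build the cis ring fusion faster than it equilibrates.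
- The allyl intermediate may lose a β-hydride.

The fallback uses known chemistry, sets out from 13 and returns at 17. It is an oxidative free-radical lactone annulation with trivalent manganese: Mn(OAc)3·2H2O, Cu(OAc)2, methyl hydrogen malonate and KOAc in AcOH at rt. The electrophilic malonyl radical adds to the diene terminus C7, the allyl radical is oxidised, and the carboxyl group closes at C6 to the α-methoxycarbonyl lactone F1 (C11 epimers, trans at C6/C7). Saponification with LiOH and relactonisation on acidification give the α-carboxy lactone F2. Aqueous formaldehyde and Et2NH, then NaOAc/AcOH (decarboxylative Mannich methylenation), install the exocyclic methylene and lead back to 17.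

Step 14. Oligomerisation may outrun closure of the strained ring, the ruthenium carbene may be drained by the α-methylene lactone, and ruthenium hydrides may shift double bonds. The fallback sets out from 27 and returns at 28, and it masks the acceptor alkene for the ring closure. Conjugate addition of Me2NH (THF, 0 °C) gives the 13-dimethylamino adduct F3 (configuration at C11 immaterial). Metathesis of its p-toluenesulfonate salt with second-generation Grubbs catalyst closes the ring to the macrocyclic amine F4. MeI converts this into the quaternary ammonium iodide F5, and aqueous NaHCO3 eliminates trimethylamine to regenerate the α-methylene lactone of 28.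

Step 13. Oxygen transfer to an allylic alcohol whose C5 substituent is cis to CH2OH and branched may be slow. Titanium may be tied up by the second hydroxyl group, and the epoxy alcohol may be opened by titanium alkoxides on long exposure. The fallback sets out from 26 and returns at 28, and it moves the epoxidation behind the ring closure. Metathesis of 26 under the conditions of step 14 gives the macrocyclic dienediol F6. In that ring the strained ring-trans C4=C5 alkene exposes only its outer face, so hydroxyl-directed epoxidation with VO(acac)2 and t-BuOOH (CH2Cl2, 0 °C) should give the 4S,5R oxirane of 28 under macrocyclic substrate control instead of reagent control.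

Further compounds
F1 | step 7 | α-methoxycarbonyl lactone (C11 epimers) | COC(=O)C1C(=O)O[C@H](/C=C(\CO[Si](c2ccccc2)(c2ccccc2)C(C)(C)C)CC/C=C\CC)[C@H]1[C@H](O[Si](CC)(CC)CC)CC(C)=C
F2 | step 7 | α-carboxy lactone (C11 epimers) | OC(=O)C1C(=O)O[C@H](/C=C(\CO[Si](c2ccccc2)(c2ccccc2)C(C)(C)C)CC/C=C\CC)[C@H]1[C@H](O[Si](CC)(CC)CC)CC(C)=C
F3 | step 14 | 13-dimethylamino adduct of 27 | CN(C)CC1C(=O)O[C@H]([C@H]2O[C@]2(CO)CC/C=C\CC)[C@H]1[C@H](OC(=O)/C(C)=C/CO)CC(C)=C
F4 | step 14 | macrocyclic amine (13-dimethylamino-11,13-dihydro 28) | CN(C)CC1C(=O)O[C@H]2[C@H]1[C@H](OC(=O)/C(C)=C/CO)C/C(C)=C\CC[C@@]1(CO)O[C@H]21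
F5 | step 14 | quaternary ammonium iodide of F4 | C[N+](C)(C)CC1C(=O)O[C@H]2[C@H]1[C@H](OC(=O)/C(C)=C/CO)C/C(C)=C\CC[C@@]1(CO)O[C@H]21.[I-]
F6 | step 13 | macrocyclic dienediol (4,5-deoxy 28) | C=C1C(=O)O[C@@H]2/C=C(\CO)CC/C=C(/C)C[C@@H](OC(=O)/C(C)=C/CO)[C@@H]12
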